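**Retrosynthetic overview**
- Last bonds: both angelates by mixed-anhydride esterification of a C2/C8 diol; the C6 acetate by enolate oxidation and acetylation trans to the side chain.
- Key disconnection: C1–C7, closed by a 7-exo vinyl-radical cyclisation across a temporary O2–SiMe2–O8 silaketal. The tether joins two enantiopure halves and delivers C7 to the face of the C2 oxygen, which sets C1.
- Ring half: an epoxyquinol from o-cresol (quinone monoketal, CBS reduction, hydroxyl-directed epoxidation, oxidation/deketalisation, Luche reduction).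
- Side-chain half: 2-bromoacrolein, Brown allylation (C8), cross-metathesis to the prenyl group, Shi epoxidation (C10).
- Ring order: the carbocycle comes from the arene; ring epoxide next; side-chain epoxide in a separate branch; a transient seven-membered silaketal ring is made in the radical step and removed afterwards.

Assumption: 2-bromoacrolein (stabilised) is bought, as are (+)-Ipc2BOMe, (S)-Me-CBS and the L-fructose-derived enantiomer of the Shi ketone.

Locants used in the names of compounds 17–26: ring C1 (bears the chain), C2 (O), C3/C4 (epoxide, C4 carries CH3), C5 (C=O), C6 (O); chain C7 (=C14H2), C8 (O), C9 (CH2), C10/C11 (epoxide, C11 = CMe2). The target is (1R,2S,3S,4S,6S,8R,10S).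

**Route**

Step 1
Reactants: 1 o-cresol (2-methylphenol)
Product: 3 4,4-dimethoxy-2-methylcyclohexa-2,5-dien-1-one, via 4-methoxy-2-methylphenol 2 (not isolated)
Conditions: PhI(OAc)2 (2.2 equiv), MeOH, 0 °C to rt
Reagents that add atoms: methanol, CO
Why: Two successive PhI(OAc)2 oxidations of the phenol with methanol capture at the free para position (oxidative dearomatisation to a p-quinone monoketal) give the achiral dienone, so no stereocentre is formed.

Step 2
Reactants: 3 4,4-dimethoxy-2-methylcyclohexa-2,5-dien-1-one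
Product: 4 (1R)-4,4-dimethoxy-2-methylcyclohexa-2,5-dien-1-ol
Conditions: (S)-2-methyl-CBS-oxazaborolidine (20 mol%), catecholborane, toluene, −78 °C; aq. NaOH work-up
Reagents that add atoms: none
Why: Corey–Bakshi–Shibata reduction in which the α-methyl-substituted vinyl arm acts as the large group, so the (S)-catalyst delivers hydride to the face that gives the (R)-carbinol by clean 1,2-reduction.

Step 3
Reactants: 4 (1R)-4,4-dimethoxy-2-methylcyclohexa-2,5-dien-1-ol
Product: 5 (1R,2R,6R)-5,5-dimethoxy-1-methyl-7-oxabicyclo[4.1.0]hept-3-en-2-ol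
Conditions: VO(acac)2 (5 mol%), t-BuOOH (1.2 equiv), CH2Cl2, 0 °C
Reagents that add atoms: tert-butyl hydroperoxide, CC(C)(C)OO
Why: Hydroxyl-directed vanadium-catalysed epoxidation (Sharpless–Michaelson type) delivers oxygen syn to the OH and to the more electron-rich trisubstituted alkene, which sets both epoxide carbons.

Step 4
Reactants: 5 (1R,2R,6R)-5,5-dimethoxy-1-methyl-7-oxabicyclo[4.1.0]hept-3-en-2-ol
Product: 7 (1S,6R)-1-methyl-7-oxabicyclo[4.1.0]hept-3-ene-2,5-dione, via epoxyquinone monoketal 6 (not isolated)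
Conditions: Dess–Martin periodinane, CH2Cl2, 0 °C to rt; then 50% aq. CF3CO2H, 0 °C
Reagents that add atoms: water, O
Why: Dess–Martin oxidation removes the carbinol centre (the chirality is now stored in the epoxide) and acid hydrolysis of the dimethyl ketal unmasks the second carbonyl, the epoxide flanked by two carbonyls being resistant to acid opening.

Step 5
Reactants: 7 (1S,6R)-1-methyl-7-oxabicyclo[4.1.0]hept-3-ene-2,5-dione
Product: 8 (1S,5S,6S)-5-hydroxy-1-methyl-7-oxabicyclo[4.1.0]hept-3-en-2-one (epoxyquinol, OH cis to the epoxide)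
Conditions: NaBH4 (0.35 equiv), CeCl3·7H2O, MeOH, −78 °C
Reagents that add atoms: none
Why: Luche 1,2-reduction in which hydride attacks the less hindered carbonyl (next to the epoxide CH, not the one next to the methyl-bearing epoxide carbon) from the face opposite the epoxide oxygen, giving the cis epoxy alcohol and setting C2.

Step 6
Reactants: 9 2-bromoacrolein; 10 allylmagnesium bromide
Product: 12 (3R)-2-bromohexa-1,5-dien-3-ol, via B-allyldiisopinocampheylborane 11 (not isolated)
Conditions: 10, (+)-Ipc2BOMe, Et2O, 0 °C to rt; then 9, −78 °C; NaOH, H2O2 work-up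
Reagents that add atoms: none
Why: Brown asymmetric allylboration through a chair Zimmerman–Traxler transition state, in which the reagent derived from (−)-α-pinene adds allyl to the Re face of the aldehyde and sets C8 as (R).

Step 7
Reactants: 12 (3R)-2-bromohexa-1,5-dien-3-ol; 13 2-methylbut-2-ene
Product: 14 (3R)-2-bromo-6-methylhepta-1,5-dien-3-ol
Conditions: 13 (large excess), second-generation Grubbs catalyst RuCl2(=CHPh)(PCy3)(H2IMes) (3 mol%), CH2Cl2, 35 °C
Reagents that add atoms: none
Why: Olefin cross-metathesis of the terminal alkene with excess 2-methylbut-2-ene installs the prenyl terminus, the brominated 1,1-disubstituted alkene being too hindered and electron-poor to enter the catalytic cycle.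

Step 8
Reactants: 14 (3R)-2-bromo-6-methylhepta-1,5-dien-3-ol
Product: 15 (2R)-3-bromo-1-[(2S)-3,3-dimethyloxiran-2-yl]but-3-en-2-ol
Conditions: L-fructose-derived Shi ketone (30 mol%), Oxone (2KHSO5·KHSO4·K2SO4), K2CO3, Bu4NHSO4, MeCN–CH2(OMe)2/aq. Na2B4O7–Na2EDTA (pH 10.5), 0 °C
Reagents that add atoms: Oxone (potassium peroxymonosulfate), [K+].[O-]S(=O)(=O)OO
Why: Shi asymmetric epoxidation in which the chiral dioxirane attacks only the electron-rich trisubstituted alkene through a spiro transition state, the L-fructose-derived ketone giving the (S)-epoxide at C10 under reagent control.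

Step 9
Reactants: 15 (2R)-3-bromo-1-[(2S)-3,3-dimethyloxiran-2-yl]but-3-en-2-ol; 8 epoxyquinol
Product: 17 tethered bromo enone (dimethylsilaketal joining O2 of 8 to O8 of 15), via chlorodimethylsilyl ether 16 (not isolated)
Conditions: 15, Me2SiCl2 (5 equiv), Et3N, CH2Cl2, −78 to 0 °C; evaporate; then 8, Et3N, DMAP (cat.), CH2Cl2, 0 °C to rt
Reagents that add atoms: dichlorodimethylsilane, C[Si](C)(Cl)Cl
Why: Temporary silicon connection in which the alcohol reacts once with excess Me2SiCl2 and, after removal of the excess, the chlorosilyl ether silylates the hydroxyl of 8, forming the mixed silaketal without touching any stereocentre.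

Step 10
Reactants: 17 tethered bromo enone
Product: 18 (1R,2S,3S,4S,8R,10S) tricyclic silaketal ketone (C1–C7 bond closed cis to O2; C6 = CH2; C7=C14H2 exocyclic on the new 1,3-dioxa-2-silepane ring)
Conditions: Bu3SnH (1.3 equiv) and AIBN (0.2 equiv) by syringe pump over 8 h, benzene (2 mM), 80 °C
Reagents that add atoms: none
Why: Proposed new method: bromine abstraction by Bu3Sn• gives the σ-vinyl radical at C7, which adds 7-exo-trig to the enone β-carbon C1 on the face held by the O2–Si–O8 tether (cis to the C2 oxygen, setting C1) before the α-keto radical at C6 takes hydrogen from Bu3SnH, the closest known reactions being the Stork vinyl-radical cyclisation onto enones and silaketal-tethered radical closures of seven-membered rings.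

Step 11
Reactants: 18 tricyclic silaketal ketone
Product: 21 (1S,2S,3S,4S,6S,8R,10S) 6-acetoxy tricyclic silaketal ketone, via lithium enolate 19 (not isolated), via lithium alkoxide 20 (not isolated)
Conditions: LiN(SiMe3)2 (1.05 equiv), THF, −78 °C; 2-(phenylsulfonyl)-3-phenyloxaziridine, −78 °C; then Ac2O, DMAP, −78 to 0 °C
Reagents that add atoms: 2-(phenylsulfonyl)-3-phenyloxaziridine, O=S(=O)(c1ccccc1)N1OC1c1ccccc1; acetic anhydride, CC(=O)OC(C)=O
Why: Enolisation is possible only toward C6 (C4 is quaternary), Davis oxaziridine hydroxylation of the enolate occurs on the face anti to the C1 substituent so that the C6 oxygen is trans to the side chain, and the lithium alkoxide is acetylated in the same flask.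

Step 12
Reactants: 21 6-acetoxy tricyclic silaketal ketone
Product: 22 (1R,2S,3S,4S,6S,8R,10S) 6-acetoxy-2,8-diol
Conditions: Bu4NF/AcOH (1:1, 2.5 equiv), THF, 0 °C
Reagents that add atoms: none
Why: Buffered fluoride cleaves both Si–O bonds of the silaketal (silyl ether deprotection) under near-neutral conditions that spare the epoxides, the acetate and the α-acetoxy ketone.

Step 13
Reactants: 22 6-acetoxy-2,8-diol; 23 angelic acid ((Z)-2-methylbut-2-enoic acid)
Product: 26 target CNP0407453.2, via mixed anhydride 24 (not isolated), via 8-O-angeloyl monoester 25 (not isolated)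
Conditions: 23 (5 equiv), 2,4,6-trichlorobenzoyl chloride (5 equiv), Et3N, toluene, rt; then 22, 75 °C
Reagents that add atoms: none
Why: Yamaguchi-type mixed-anhydride esterification run without a nucleophilic catalyst acylates both secondary alcohols while keeping the (Z)-geometry of the angeloyl group (no addition–elimination route to the tiglate) and all stereocentres.

**Compound list**

1 | 2-methylphenol (o-cresol) | Cc1ccccc1O | starting material
2 | 4-methoxy-2-methylphenol | COc1ccc(O)c(C)c1 | intermediate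
3 | 4,4-dimethoxy-2-methylcyclohexa-2,5-dien-1-one | COC1(OC)C=CC(=O)C(C)=C1 | intermediate
4 | (1R)-4,4-dimethoxy-2-methylcyclohexa-2,5-dien-1-ol | COC1(OC)C=C[C@@H](O)C(C)=C1 | intermediate
5 | (1R,2R,6R)-5,5-dimethoxy-1-methyl-7-oxabicyclo[4.1.0]hept-3-en-2-ol | COC1(OC)C=C[C@@H](O)[C@@]2(C)O[C@@H]12 | intermediate
6 | (1S,6R)-5,5-dimethoxy-1-methyl-7-oxabicyclo[4.1.0]hept-3-en-2-one | COC1(OC)C=CC(=O)[C@@]2(C)O[C@@H]12 | intermediate
7 | (1S,6R)-1-methyl-7-oxabicyclo[4.1.0]hept-3-ene-2,5-dione | O=C1C=CC(=O)[C@@]2(C)O[C@@H]12 | intermediate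
8 | (1S,5S,6S)-5-hydroxy-1-methyl-7-oxabicyclo[4.1.0]hept-3-en-2-one | O[C@H]1C=CC(=O)[C@@]2(C)O[C@@H]12 | intermediate
9 | 2-bromoprop-2-enal (2-bromoacrolein) | C=C(Br)C=O | starting material
10 | allylmagnesium bromide | C=CC[Mg]Br | starting material
11 | B-allyldiisopinocampheylborane from (−)-α-pinene | C[C@@H]1[C@@H](B(CC=C)[C@H]3C[C@H]4C[C@@H]([C@@H]3C)C4(C)C)C[C@H]2C[C@@H]1C2(C)C | intermediate
12 | (3R)-2-bromohexa-1,5-dien-3-ol | C=C(Br)[C@@H](CC=C)O | intermediate
13 | 2-methylbut-2-ene | CC=C(C)C | starting material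
14 | (3R)-2-bromo-6-methylhepta-1,5-dien-3-ol | C=C(Br)[C@@H](CC=C(C)C)O | intermediate
15 | (2R)-3-bromo-1-[(2S)-3,3-dimethyloxiran-2-yl]but-3-en-2-ol | C=C(Br)[C@@H](C[C@@H]1OC1(C)C)O | intermediate
16 | chlorodimethylsilyl ether of 15 | C=C(Br)[C@@H](C[C@@H]1OC1(C)C)O[Si](C)(C)Cl | intermediate
17 | mixed dimethylsilaketal, ring (2S,3S,4S) epoxy enone on O2, chain (8R,10S) 2-bromoallylic epoxide on O8 | C=C(Br)[C@@H](C[C@@H]1OC1(C)C)O[Si](C)(C)O[C@H]1C=CC(=O)[C@@]2(C)O[C@@H]12 | intermediate
18 | (1R,2S,3S,4S,8R,10S) tricyclic silaketal ketone, C6 = CH2 | C=C([C@@H]1[C@H](O3)[C@@H]2O[C@]2(C)C(=O)C1)[C@@H](C[C@@H]1OC1(C)C)O[Si]3(C)C | intermediate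
19 | lithium enolate of 18 (C5–OLi, C5=C6) | C=C([C@@H]1[C@H](O3)[C@@H]2O[C@]2(C)C(O[Li])=C1)[C@@H](C[C@@H]1OC1(C)C)O[Si]3(C)C | intermediate
20 | lithium alkoxide of the (6S)-6-hydroxy ketone | C=C([C@@H]1[C@H](O3)[C@@H]2O[C@]2(C)C(=O)[C@H]1O[Li])[C@@H](C[C@@H]1OC1(C)C)O[Si]3(C)C | intermediate
21 | (1S,2S,3S,4S,6S,8R,10S) 6-acetoxy tricyclic silaketal ketone | C=C([C@@H]1[C@H](O3)[C@@H]2O[C@]2(C)C(=O)[C@H]1OC(C)=O)[C@@H](C[C@@H]1OC1(C)C)O[Si]3(C)C | intermediate
22 | (1R,2S,3S,4S,6S,8R,10S) 6-acetoxy-2,8-diol | C=C([C@@H]1[C@H](O)[C@@H]2O[C@]2(C)C(=O)[C@H]1OC(C)=O)[C@@H](C[C@@H]1OC1(C)C)O | intermediate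
23 | angelic acid, (Z)-2-methylbut-2-enoic acid | OC(=O)/C(C)=C\C | starting material
24 | angelic 2,4,6-trichlorobenzoic anhydride | O=C(OC(=O)/C(C)=C\C)c1c(Cl)cc(Cl)cc1Cl | intermediate
25 | 8-O-angeloyl monoester of 22 | C=C([C@@H]1[C@H](O)[C@@H]2O[C@]2(C)C(=O)[C@H]1OC(C)=O)[C@@H](C[C@@H]1OC1(C)C)OC(=O)/C(C)=C\C | intermediate
26 | CNP0407453.2, (1S,3S,4R,5S,6S)-3-acetoxy-4-{(3R)-4-[(2S)-3,3-dimethyloxiran-2-yl]-3-[(Z)-2-methylbut-2-enoyloxy]but-1-en-2-yl}-1-methyl-2-oxo-7-oxabicyclo[4.1.0]heptan-5-yl (Z)-2-methylbut-2-enoate | C=C([C@@H]1[C@H](OC(=O)/C(C)=C\C)[C@@H]2O[C@]2(C)C(=O)[C@H]1OC(C)=O)[C@@H](C[C@@H]1OC1(C)C)OC(=O)/C(C)=C\C | target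

**Step count and risks**

Total step count: 13. Longest linear sequence: 10 (steps 1–5, then 9–13); steps 6–8 form the second branch.

The three steps most likely to fail:

Step 10 (key radical ring closure). The 7-exo addition must outrun direct reduction of the vinyl radical, 1,5- and 1,6-hydrogen transfer (Si–CH3, C2–H), and attack of Bu3Sn• on the epoxy enone carbonyl. The fallback sets out from 15 and comes back at 18. It makes the same C7 radical reversibly instead of by halogen abstraction. Bu4NF·3H2O in DMF at 60 °C dehydrobrominates 15 to the alkynol (2R)-1-[(2S)-3,3-dimethyloxiran-2-yl]but-3-yn-2-ol F1. The two-stage silylation of step 9 (Me2SiCl2, Et3N; then 8) gives the alkynyl silaketal F2. Bu3SnH/AIBN in dilute benzene at 80 °C then adds Bu3Sn• to the alkyne terminus (Stork hydrostannylative vinyl-radical cyclisation). A radical that fails to cyclise reverts to the alkyne rather than being lost, and 7-exo closure gives the C14-tributylstannyl tricyclic ketone F3. Protodestannylation with pyridinium 4-methylbenzenesulfonate in CH2Cl2 returns 18.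

Step 2 (enantioselectivity of the CBS reduction). Both ketone substituents are vinyl groups that differ only by an α-methyl, so the ee may be moderate. The fallback sets out from 3 and comes back at 4. NaBH4/CeCl3·7H2O in MeOH gives the racemic dienol 4,4-dimethoxy-2-methylcyclohexa-2,5-dien-1-ol F4. Burkholderia cepacia lipase with vinyl acetate in t-BuOMe is expected to acylate the (R)-alcohol (Kazlauskas rule), giving (1R)-4,4-dimethoxy-2-methylcyclohexa-2,5-dien-1-yl acetate F5. This is separated from the unreacted (S)-alcohol (which can be re-oxidised to 3) and methanolysed with K2CO3/MeOH to 4.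

Step 5 (which of the two carbonyls of 7 is reduced, and from which face). The fallback sets out from 5 and comes back at 17. It keeps only one carbonyl in the molecule at the hydride stage. Aqueous CF3CO2H hydrolyses the ketal of 5 without prior oxidation to the hydroxy enone (1R,5R,6R)-5-hydroxy-6-methyl-7-oxabicyclo[4.1.0]hept-3-en-2-one F6. Luche reduction of its single C=O, anti to the epoxide oxygen, gives the diol (1R,2R,5S,6S)-1-methyl-7-oxabicyclo[4.1.0]hept-3-ene-2,5-diol F7. Chlorosilane 16 (Et3N, DMAP, CH2Cl2, −40 °C) should silylate the less hindered C2 hydroxyl, which sits next to an epoxide CH, in preference to the C5 hydroxyl next to the fully substituted C4, giving the tethered C5 alcohol F8. Dess–Martin oxidation of that alcohol gives 17.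

**Further compounds**

F1 | step 10 | (2R)-1-[(2S)-3,3-dimethyloxiran-2-yl]but-3-yn-2-ol | C#C[C@@H](C[C@@H]1OC1(C)C)O
F2 | step 10 | alkynyl silaketal (dimethylsilaketal joining O2 of 8 to O8 of F1) | C#C[C@@H](C[C@@H]1OC1(C)C)O[Si](C)(C)O[C@H]1C=CC(=O)[C@@]2(C)O[C@@H]12
F3 | step 10 | C14-tributylstannyl tricyclic ketone (18 with SnBu3 on the exocyclic methylene, E/Z mixture) | CCCC[Sn](CCCC)(CCCC)C=C([C@@H]1[C@H](O3)[C@@H]2O[C@]2(C)C(=O)C1)[C@@H](C[C@@H]1OC1(C)C)O[Si]3(C)C
F4 | step 2 | racemic 4,4-dimethoxy-2-methylcyclohexa-2,5-dien-1-ol | COC1(OC)C=CC(O)C(C)=C1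
F5 | step 2 | (1R)-4,4-dimethoxy-2-methylcyclohexa-2,5-dien-1-yl acetate | COC1(OC)C=C[C@@H](OC(C)=O)C(C)=C1
F6 | step 5 | (1R,5R,6R)-5-hydroxy-6-methyl-7-oxabicyclo[4.1.0]hept-3-en-2-one | O=C1C=C[C@@H](O)[C@@]2(C)O[C@@H]12
F7 | step 5 | (1R,2R,5S,6S)-1-methyl-7-oxabicyclo[4.1.0]hept-3-ene-2,5-diol | O[C@H]1C=C[C@@H](O)[C@@]2(C)O[C@@H]12
F8 | step 5 | tethered C5 alcohol (17 with CH–OH in place of the C5 carbonyl, OH cis to the epoxide) | C=C(Br)[C@@H](C[C@@H]1OC1(C)C)O[Si](C)(C)O[C@H]1C=C[C@@H](O)[C@@]2(C)O[C@@H]12
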